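(The numbers in the tables are simulated from invented constants, and the scatter is random.)

Sunday's flask cannot hold more X than 50.0% of its E charged, since each X has cost two L and this flask is charged with 1.00 equivalents of L. That bound is a sum on the budget of L, and the dispute is over what the budget buys in the other flasks.

| flask | E | L | remark | time |
|---|---|---|---|---|
| green | 0.14 M | 0.13 M | run made earlier |  |
| Wednesday's | 0.060 M | 0.500 M |  | 8.0 d |
| Friday's | 0.060 M | 0.130 M |  | 8.0 d |
| Monday's | 0.13 M | 0.500 M |  | 8.0 d |
| Sunday's | 0.13 M | 0.130 M |  | 8.0 d |

green run (percent of the E charged)

| time / d | X / % |
|---|---|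
| 1.25 | 14.0 |
| 2.50 | 20.4 |
| 4.00 | 23.9 |
| 5.00 | 23.8 |

(readings scatter by 0.5 percentage points)

1. the flasks put in order of amount of X, in percent of the E charged, best first, at 8.0 d (Wednesday's / Friday's / Monday's / Sunday's)
2. the same order at 20 h (Wednesday's / Friday's / Monday's / Sunday's)
3. the amount of X, in percent of the E charged of the flask you put first, at 8.0 d
4. the amount of X, in percent of the E charged of the flask you put last, at 8.0 d

- the earlier runs were read with a standard deviation of 0.5 percentage points
- reactions considered so far: E + L -> Z; L + Z -> X; L + X -> Q; L + Q -> D; L + X -> G

Each listed step takes one L. If each step is taken as second order, the rate of making X divided by the rate of spending L contains neither L nor time, so it depends on the composition in fractions of the charge.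

In green, which is charged with 0.929 equivalents, X reads 23.9% and then 23.8%, a difference within the scatter of 0.5 percentage points. I therefore take L in green as the limiting reagent and, as my own assumption, count its 0.929 equivalents as used by then. This gives my carried quantity, the yield per equivalent, meaning X in fractions of the E charged divided by equivalents of L spent: 25.7%, a reading with the scatter of its X.

My view is that this yield holds up to about two equivalents spent. Friday's is charged with 2.17 equivalents, so I expect 55.8% of X there if these are used by the end.

The opposing view is the forecast's: X climbs to a peak and is then lost. It puts the flasks as Friday's > Sunday's > Monday's > Wednesday's and at 20 h as Wednesday's > Monday's > Friday's > Sunday's. It gives the first flask 38%, within 32% to 44%, and the last 0.2%, within 0% to 3%. Its ground is: “The peak X should be about 40%, near two equivalents consumed.”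

The flasks give Friday's > Sunday's > Monday's > Wednesday's, and at 20 h Wednesday's > Monday's > Friday's > Sunday's, both as forecast. X at the end is 52.2% in Friday's, 26.9% in Sunday's, 9.52% in Monday's and 0.467% in Wednesday's.

    E + L → Z (k = 0.320 /M/h)
    L + Z → X (k = 0.340 /M/h)
    L + X → Q (k = 0.0120 /M/h)
    L + Q → D (k = 0.540 /M/h)
    L + X → G (k = 0.0820 /M/h)

Friday's, with 10.3% of its own L left, has spent 1.94 equivalents and holds 26.9% of X per equivalent, beside the 25.7% read from green. The forecast's overshoot fits Monday's and Wednesday's, which spent 3.02 and 3.12 equivalents. The neighbouring flask is Friday's with 0.036 M of E, so 3.61 equivalents. With 33% of its own L left it has spent 2.42, for which 25.7% per equivalent gives 62.2%. It holds 46.6% of X, 19.3% per equivalent, beside 40.3% of G.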